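**Retrosynthetic overview**

1. The target comes from its 5,7-bis-MOM ether 18 by mild acetal cleavage. The benzene ring is bought (2-methoxyresorcinol) and decorated by C–H borylation/oxidation and two directed ortho-metalations (prenyl, then boron).
2. Enabling feature: in the dihydropyranone ring the α-ketol C3(OH)–C4(=O) sits next to the benzylic, O1-bearing C2. This is the 1,2-shifted isomer of a 3-oxido-2-phenyl-2,3-dihydrobenzofuran-3-carbaldehyde, in which C2 moves from the carbinol carbon (future C4) to the formyl carbon (future C3). The pyranone ring is therefore made by one-carbon expansion of a dihydrofuran ring.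
3. That dihydrobenzofuran is not isolated. It forms in the same flask from the acyclic (2R,3S)-epoxy aldehyde 15 when fluoride unmasks the ortho phenoxide, which opens the epoxide at its benzylic carbon.
4. 15 comes from Sharpless epoxidation and oxidation of the (E)-2-aryl-3-phenylallyl alcohol 13, itself from Suzuki coupling of the hexasubstituted arylboronate 10 with (Z)-2-bromo-3-phenylallyl alcohol 12.
5. Ring order: benzene (given) → oxirane (step 9) → dihydrofuran (transient, step 11) → dihydropyranone (step 11).

Key step: step 11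

Remark: 2-methoxyresorcinol (1), (Z)-α-bromocinnamaldehyde (11) and all reagents are taken as commercially available; the anionic intermediates 16 and 17 are drawn as tetrabutylammonium salts and the aryllithiums as monomers.

**Route**

Step 1
Reactants: 1 2-methoxyresorcinol (2-methoxybenzene-1,3-diol)
Product: 2 2-methoxy-3-[(triisopropylsilyl)oxy]phenol
Conditions: TIPSCl (0.9 equiv), imidazole, DMF, 0 °C → rt
Reagents that add atoms: triisopropylsilyl chloride, CC(C)[Si](Cl)(C(C)C)C(C)C
Why: Silyl etherification of the symmetric diol with a deficit of the bulky chloride should give mostly the mono-ether (bis-ether and recovered diol are separable), which marks the oxygen that later becomes ring oxygen O1.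

Step 2
Reactants: 2 2-methoxy-3-[(triisopropylsilyl)oxy]phenol
Product: 3 triisopropyl[2-methoxy-3-(methoxymethoxy)phenoxy]silane
Conditions: MOMCl, i-Pr2NEt, CH2Cl2, 0 °C → rt
Reagents that add atoms: chloromethyl methyl ether, COCCl
Why: O-alkylation of the remaining phenol (MOM acetal formation) protects the future 7-OH with a group that later directs ortho-lithiation; the silyl group cannot migrate across the intervening methoxy carbon.

Step 3
Reactants: 3 triisopropyl[2-methoxy-3-(methoxymethoxy)phenoxy]silane
Product: 5 4-methoxy-3-(methoxymethoxy)-5-[(triisopropylsilyl)oxy]phenol, via arylboronate 4 (not isolated)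
Conditions: [Ir(OMe)(cod)]2 (1.5 mol %), dtbpy (3 mol %), B2pin2, THF, 80 °C; then Oxone, acetone/H2O, 0 °C → rt
Reagents that add atoms: bis(pinacolato)diboron, CC1(C)OB(OC1(C)C)B1OC(C)(C)C(C)(C)O1 (boron carried in 4 only); Oxone (potassium peroxymonosulfate), [K+].OOS(=O)(=O)[O-]
Why: Sterically controlled iridium-catalysed C–H borylation should occur only at the one ring C–H without an ortho substituent (para to OMe), and oxidation of the C–B bond in the same flask installs the oxygen that becomes 5-OH.

Step 4
Reactants: 5 4-methoxy-3-(methoxymethoxy)-5-[(triisopropylsilyl)oxy]phenol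
Product: 6 triisopropyl[2-methoxy-3,5-bis(methoxymethoxy)phenoxy]silane
Conditions: MOMCl, i-Pr2NEt, CH2Cl2, 0 °C → rt
Reagents that add atoms: chloromethyl methyl ether, COCCl
Why: MOM acetal formation on the new phenol completes a tetra-oxygenated arene in which the three phenolic oxygens are differentiated (one silyl, two MOM).

Step 5
Reactants: 6 triisopropyl[2-methoxy-3,5-bis(methoxymethoxy)phenoxy]silane
Product: 8 triisopropyl[2-methoxy-3,5-bis(methoxymethoxy)-4-(3-methylbut-2-en-1-yl)phenoxy]silane, via aryllithium 7 (not isolated)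
Conditions: n-BuLi, THF, 0 °C; then CuBr·SMe2 (10 mol %), prenyl bromide, −78 °C → rt
Reagents that add atoms: n-butyllithium, [Li]CCCC (lithium carried in 7 only); prenyl bromide (1-bromo-3-methylbut-2-ene), CC(C)=CCBr
Why: Directed ortho-metalation should take place at the C–H flanked by two OMOM groups (cooperative direction), and copper-catalysed SN2 allylation of the aryllithium puts the prenyl group between the future 5- and 7-oxygens.

Step 6
Reactants: 8 triisopropyl[2-methoxy-3,5-bis(methoxymethoxy)-4-(3-methylbut-2-en-1-yl)phenoxy]silane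
Product: 10 triisopropyl[2-methoxy-3,5-bis(methoxymethoxy)-4-(3-methylbut-2-en-1-yl)-6-(4,4,5,5-tetramethyl-1,3,2-dioxaborolan-2-yl)phenoxy]silane, via aryllithium 9 (not isolated)
Conditions: n-BuLi, THF, −40 °C; then i-PrOBpin, −78 °C → rt; H2O
Reagents that add atoms: n-butyllithium, [Li]CCCC (lithium carried in 9 only); 2-isopropoxy-4,4,5,5-tetramethyl-1,3,2-dioxaborolane, CC(C)OB1OC(C)(C)C(C)(C)O1
Why: A second OMOM-directed ortho-metalation at the only remaining ring C–H, with borate trapping at low temperature to outrun O→C silyl migration and lateral metalation of the prenyl CH2, should give the chromatography-stable pinacol boronate.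

Step 7
Reactants: 11 (Z)-2-bromo-3-phenylprop-2-enal (α-bromocinnamaldehyde)
Product: 12 (Z)-2-bromo-3-phenylprop-2-en-1-ol
Conditions: NaBH4, CeCl3·7H2O, MeOH, 0 °C
Reagents that add atoms: none
Why: Luche 1,2-reduction of the enal leaves the vinyl bromide and the alkene geometry (Br cis to phenyl) untouched.

Step 8
Reactants: 10 the arylboronate from step 6; 12 (Z)-2-bromo-3-phenylprop-2-en-1-ol
Product: 13 (E)-2-{3-methoxy-4,6-bis(methoxymethoxy)-5-(3-methylbut-2-en-1-yl)-2-[(triisopropylsilyl)oxy]phenyl}-3-phenylprop-2-en-1-ol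
Conditions: Pd(OAc)2 (5 mol %), SPhos (10 mol %), K3PO4, toluene/H2O, 80 °C
Reagents that add atoms: none
Why: Suzuki–Miyaura coupling with a dialkylbiarylphosphine ligand suited to di-ortho-substituted boronates replaces bromine by the aryl group with retention, so the aryl ends cis to phenyl and CH2OH trans to it (E).

Step 9
Reactants: 13 the (E)-allylic alcohol from step 8
Product: 14 [(2S,3S)-2-{3-methoxy-4,6-bis(methoxymethoxy)-5-(3-methylbut-2-en-1-yl)-2-[(triisopropylsilyl)oxy]phenyl}-3-phenyloxiran-2-yl]methanol
Conditions: Ti(Oi-Pr)4 (20 mol %), L-(+)-DET (25 mol %), t-BuOOH, 4 Å MS, CH2Cl2, −20 °C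
Reagents that add atoms: tert-butyl hydroperoxide, CC(C)(C)OO
Why: Sharpless asymmetric epoxidation with L-(+)-tartrate should deliver oxygen to the face that gives the (2S,3S) epoxide (as for (E)-2,3-diphenylallyl and cinnamyl alcohol), setting the benzylic centre that becomes C2; the prenyl alkene, which cannot bind titanium, is not epoxidised.

Step 10
Reactants: 14 the (2S,3S)-epoxy alcohol from step 9
Product: 15 (2R,3S)-2-{3-methoxy-4,6-bis(methoxymethoxy)-5-(3-methylbut-2-en-1-yl)-2-[(triisopropylsilyl)oxy]phenyl}-3-phenyloxirane-2-carbaldehyde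
Conditions: Dess–Martin periodinane, pyridine, CH2Cl2, 0 °C → rt
Reagents that add atoms: none
Why: Buffered Dess–Martin oxidation gives the aldehyde without touching the epoxide, and the quaternary α-carbon cannot epimerise (the descriptor at C2 changes only through CIP priorities).

Step 11
Reactants: 15 the (2R,3S)-epoxy aldehyde from step 10
Product: 18 (2R,3R)-3-hydroxy-8-methoxy-5,7-bis(methoxymethoxy)-6-(3-methylbut-2-en-1-yl)-2-phenylchroman-4-one, via phenoxide 16 (not isolated), via alkoxide-aldehyde 17 (not isolated)
Conditions: TBAF (1.2 equiv), 4 Å MS, THF, −40 → 0 °C; then AcOH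
Reagents that add atoms: tetrabutylammonium fluoride, CCCC[N+](CCCC)(CCCC)CCCC.[F-] (counter-ion of 16 and 17 only)
Why: Proposed new method: fluoride unmasks phenoxide 16, which opens the epoxide at the benzylic carbon in an SN2 sense (5-endo-type closure of the dihydrofuran ring with inversion; attack at the quaternary carbon would need a four-membered ring) to give the tertiary alkoxide 17, a 3-oxido-2,3-dihydrobenzofuran-3-carbaldehyde, whose C2–C3 ring bond then shifts from the carbinol carbon to the formyl carbon (anionic α-ketol shift), so the six-membered dihydropyranone is formed by this 1,2-shift (ring expansion by one carbon, not a cyclisation) and the aldehyde becomes the more stable aryl-conjugated ketone. The closest known reaction types are the phenoxide cyclisation of ortho-hydroxystilbene oxides to 2-aryl-2,3-dihydrobenzofuran-3-ols and the ring-expanding α-ketol (acyloin) rearrangement of cyclic tertiary α-hydroxy aldehydes and ketones (D-homoannulation); their combination on this benzo-fused oxacycle has not been shown. C2 of the product is the benzylic epoxide carbon set in step 9, inverted once in the epoxide opening and carried through the shift with retention at the migrating carbon. C3 is created in the shift: with a non-chelating tetrabutylammonium counter-ion the alkoxide and formyl oxygens should lie antiperiplanar, which for the cis-2-phenyl/3-oxido diastereomer 17 exposes the formyl face that leads to the 2,3-trans (2R,3R) product, which is also the thermodynamically preferred epimer. The step needs C2 to migrate instead of aryl carbon C3a: under anionic conditions the electron-rich tetra-oxygenated aryl is a poor migrating group and gains conjugation with the new ketone by staying, C2 is benzylic and α-oxygenated, and a bridged aryl shift is strained inside the fused ring. It also needs the phenoxide to attack faster than it ionises the epoxide to an ortho-quinone methide, which the formyl group on the quaternary carbon and the low temperature should disfavour.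

Step 12
Reactants: 18 the bis-MOM dihydroflavonol from step 11
Product: 20 (2R,3R)-3,5,7-trihydroxy-8-methoxy-6-(3-methylbut-2-en-1-yl)-2-phenylchroman-4-one, via mono-MOM ether 19 (not isolated)
Conditions: HCl (1.25 M in MeOH), 0 °C → rt
Reagents that add atoms: none
Why: Acid-catalysed transacetalisation to methanol should cleave both aryl MOM ethers (the one peri to the ketone first); dilute acid at low temperature is chosen so the prenyl group does not cyclise onto a flanking phenol, and neither stereocentre is labile under acid.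

**Compound list**

1 | 2-methoxybenzene-1,3-diol (2-methoxyresorcinol) | COc1c(O)cccc1O | starting material
2 | 2-methoxy-3-[(triisopropylsilyl)oxy]phenol | COc1c(O)cccc1O[Si](C(C)C)(C(C)C)C(C)C | intermediate
3 | triisopropyl[2-methoxy-3-(methoxymethoxy)phenoxy]silane | COCOc1cccc(O[Si](C(C)C)(C(C)C)C(C)C)c1OC | intermediate
4 | triisopropyl[2-methoxy-3-(methoxymethoxy)-5-(4,4,5,5-tetramethyl-1,3,2-dioxaborolan-2-yl)phenoxy]silane | COCOc1cc(B2OC(C)(C)C(C)(C)O2)cc(O[Si](C(C)C)(C(C)C)C(C)C)c1OC | intermediate
5 | 4-methoxy-3-(methoxymethoxy)-5-[(triisopropylsilyl)oxy]phenol | COCOc1cc(O)cc(O[Si](C(C)C)(C(C)C)C(C)C)c1OC | intermediate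
6 | triisopropyl[2-methoxy-3,5-bis(methoxymethoxy)phenoxy]silane | COCOc1cc(OCOC)cc(O[Si](C(C)C)(C(C)C)C(C)C)c1OC | intermediate
7 | [3-methoxy-2,6-bis(methoxymethoxy)-4-(triisopropylsilyloxy)phenyl]lithium | COCOc1c([Li])c(OCOC)cc(O[Si](C(C)C)(C(C)C)C(C)C)c1OC | intermediate
8 | triisopropyl[2-methoxy-3,5-bis(methoxymethoxy)-4-(3-methylbut-2-en-1-yl)phenoxy]silane | COCOc1c(CC=C(C)C)c(OCOC)cc(O[Si](C(C)C)(C(C)C)C(C)C)c1OC | intermediate
9 | [3-methoxy-4,6-bis(methoxymethoxy)-5-(3-methylbut-2-en-1-yl)-2-(triisopropylsilyloxy)phenyl]lithium | COCOc1c(CC=C(C)C)c(OCOC)c([Li])c(O[Si](C(C)C)(C(C)C)C(C)C)c1OC | intermediate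
10 | triisopropyl[2-methoxy-3,5-bis(methoxymethoxy)-4-(3-methylbut-2-en-1-yl)-6-(4,4,5,5-tetramethyl-1,3,2-dioxaborolan-2-yl)phenoxy]silane | COCOc1c(CC=C(C)C)c(OCOC)c(B2OC(C)(C)C(C)(C)O2)c(O[Si](C(C)C)(C(C)C)C(C)C)c1OC | intermediate
11 | (Z)-2-bromo-3-phenylprop-2-enal | O=C/C(Br)=C/c1ccccc1 | starting material
12 | (Z)-2-bromo-3-phenylprop-2-en-1-ol | OC/C(Br)=C/c1ccccc1 | intermediate
13 | (E)-2-{3-methoxy-4,6-bis(methoxymethoxy)-5-(3-methylbut-2-en-1-yl)-2-[(triisopropylsilyl)oxy]phenyl}-3-phenylprop-2-en-1-ol | OC/C(=C/c1ccccc1)c1c(OCOC)c(CC=C(C)C)c(OCOC)c(OC)c1O[Si](C(C)C)(C(C)C)C(C)C | intermediate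
14 | [(2S,3S)-2-{3-methoxy-4,6-bis(methoxymethoxy)-5-(3-methylbut-2-en-1-yl)-2-[(triisopropylsilyl)oxy]phenyl}-3-phenyloxiran-2-yl]methanol | OC[C@]1(c3c(OCOC)c(CC=C(C)C)c(OCOC)c(OC)c3O[Si](C(C)C)(C(C)C)C(C)C)O[C@H]1c2ccccc2 | intermediate
15 | (2R,3S)-2-{3-methoxy-4,6-bis(methoxymethoxy)-5-(3-methylbut-2-en-1-yl)-2-[(triisopropylsilyl)oxy]phenyl}-3-phenyloxirane-2-carbaldehyde | O=C[C@]1(c3c(OCOC)c(CC=C(C)C)c(OCOC)c(OC)c3O[Si](C(C)C)(C(C)C)C(C)C)O[C@H]1c2ccccc2 | intermediate
16 | tetrabutylammonium 2-[(2R,3S)-2-formyl-3-phenyloxiran-2-yl]-6-methoxy-3,5-bis(methoxymethoxy)-4-(3-methylbut-2-en-1-yl)phenoxide | CCCC[N+](CCCC)(CCCC)CCCC.O=C[C@]1(c3c(OCOC)c(CC=C(C)C)c(OCOC)c(OC)c3[O-])O[C@H]1c2ccccc2 | intermediate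
17 | tetrabutylammonium (2R,3R)-3-formyl-7-methoxy-4,6-bis(methoxymethoxy)-5-(3-methylbut-2-en-1-yl)-2-phenyl-2,3-dihydrobenzofuran-3-olate | CCCC[N+](CCCC)(CCCC)CCCC.O=C[C@@]1([O-])c2c(OCOC)c(CC=C(C)C)c(OCOC)c(OC)c2O[C@@H]1c1ccccc1 | intermediate
18 | (2R,3R)-3-hydroxy-8-methoxy-5,7-bis(methoxymethoxy)-6-(3-methylbut-2-en-1-yl)-2-phenylchroman-4-one | COc1c(OCOC)c(CC=C(C)C)c(OCOC)c2c1O[C@H](c1ccccc1)[C@@H](O)C2=O | intermediate
19 | (2R,3R)-3,5-dihydroxy-8-methoxy-7-(methoxymethoxy)-6-(3-methylbut-2-en-1-yl)-2-phenylchroman-4-one | COc1c(OCOC)c(CC=C(C)C)c(O)c2c1O[C@H](c1ccccc1)[C@@H](O)C2=O | intermediate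
20 | (2R,3R)-3,5,7-trihydroxy-8-methoxy-6-(3-methylbut-2-en-1-yl)-2-phenylchroman-4-one | COc1c(O)c(CC=C(C)C)c(O)c2c1O[C@H](c1ccccc1)[C@@H](O)C2=O | target

**Step count and risks**

Total step count: 12. Longest linear sequence: 11 steps (steps 1–6 and 8–12; step 7 is a one-step side branch).

Steps most likely to fail:

(i) Step 11 (labelled step). Three processes may interfere. The phenoxide may ionise the epoxide to an ortho-quinone methide, which fragments by a vinylogous retro-aldol. The aryl carbon may migrate in place of C2. The shift may pass through the syn alignment and give the 2,3-cis epimer. The fallback uses only established chemistry and gives up the five-membered intermediate. It sets out from 8: lithiation as in step 6 (aryllithium 9) and acylation with commercial methyl (2R,3S)-3-phenylglycidate at −78 °C should stop at the ketone because of the two ortho substituents. This gives the 2′-silyloxychalcone epoxide {3-methoxy-4,6-bis(methoxymethoxy)-5-(3-methylbut-2-en-1-yl)-2-[(triisopropylsilyl)oxy]phenyl}[(2R,3S)-3-phenyloxiran-2-yl]methanone F1. TBAF in THF then frees the phenoxide, which opens the epoxide at the benzylic carbon in the well-known 6-endo cyclisation of 2′-hydroxychalcone epoxides (inversion at C2, epoxide oxygen retained as 3-OH). The route is rejoined at 18.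

(ii) Step 9. The bulky di-ortho-substituted aryl group at C2 may slow oxygen transfer and erode facial selectivity, and the electron-rich aryl epoxide may be opened solvolytically in the titanium alkoxide medium. The fallback sets out from 13: MnO2 oxidation gives the enal (E)-2-{3-methoxy-4,6-bis(methoxymethoxy)-5-(3-methylbut-2-en-1-yl)-2-[(triisopropylsilyl)oxy]phenyl}-3-phenylprop-2-enal F2. Iminium-catalysed asymmetric Weitz–Scheffer epoxidation with aqueous H2O2 and a cinchona-derived primary amine salt (pseudo-enantiomer chosen for the 2R,3S product) then gives the epoxy aldehyde directly. This nucleophilic epoxidation does not touch the prenyl alkene and avoids the epoxy alcohol. The route is rejoined at 15.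

(iii) Step 8. The di-ortho-alkoxy arylboronate may protodeboronate, and transmetalation at the hindered carbon may be slow. The fallback sets out from 8: aryllithium 9 is transmetalated with MgBr2·OEt2 to the Grignard reagent [3-methoxy-4,6-bis(methoxymethoxy)-5-(3-methylbut-2-en-1-yl)-2-(triisopropylsilyloxy)phenyl]magnesium bromide F3. F3 is added to the magnesium alkoxide of commercial 3-phenylprop-2-yn-1-ol (CuI cat., THF/toluene, reflux) in the hydroxyl-directed anti-carbomagnesiation mode (aryl to C2, magnesium to C3). Protonation gives the same E allylic alcohol without a boron intermediate. The route is rejoined at 13.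

Further compounds
F1 | step 11 | {3-methoxy-4,6-bis(methoxymethoxy)-5-(3-methylbut-2-en-1-yl)-2-[(triisopropylsilyl)oxy]phenyl}[(2R,3S)-3-phenyloxiran-2-yl]methanone | O=C(c3c(OCOC)c(CC=C(C)C)c(OCOC)c(OC)c3O[Si](C(C)C)(C(C)C)C(C)C)[C@@H]1O[C@H]1c2ccccc2
F2 | step 9 | (E)-2-{3-methoxy-4,6-bis(methoxymethoxy)-5-(3-methylbut-2-en-1-yl)-2-[(triisopropylsilyl)oxy]phenyl}-3-phenylprop-2-enal | O=C/C(=C/c1ccccc1)c1c(OCOC)c(CC=C(C)C)c(OCOC)c(OC)c1O[Si](C(C)C)(C(C)C)C(C)C
F3 | step 8 | [3-methoxy-4,6-bis(methoxymethoxy)-5-(3-methylbut-2-en-1-yl)-2-(triisopropylsilyloxy)phenyl]magnesium bromide | COCOc1c(CC=C(C)C)c(OCOC)c([Mg]Br)c(O[Si](C(C)C)(C(C)C)C(C)C)c1OC
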